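**Retrosynthetic overview**
- The three phenols travel as MOM ethers and are freed in the last step. Rings A and B are bought as benzene rings. Ring C is the only ring built, in the penultimate step.
- Ring C is cut at O1–C8a and C4–C4a at once. A ring-A aryne (C4a≡C8a) is annulated with the intact chain O1–C2–C3–C4 of an (S)-β-silyloxy ester that already carries ring B and the C2 stereocentre.
- Enabling feature: C8a and C4a are neighbours on a ring A whose other four carbons (C5–C8) are all substituted, so only one aryne can form. The C5 oxygen next to C4a polarises the aryne so that O1 enters at C8a and the carbanion appears at C4a. The chain O1–C2–C3–C4 is an aldol unit, nucleophilic at O1 and electrophilic at C4, spaced for six-ring closure.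
- Aryne precursor from 2,4,6-trihydroxybenzaldehyde: hydrogen-bond-controlled bis-MOM protection, CHO to CH3 (C8 methyl), directed ortho metalation/prenylation at C6, iodination at C4a, retro-Brook silyl shift and triflation at C8a.
- Ester partner from 4'-hydroxyacetophenone: MOM ether, Claisen condensation with dimethyl carbonate, Noyori asymmetric transfer hydrogenation (sets C2 as S), O-silylation.

Key step: step 10

Assumption: positions in all ring-A intermediates are quoted in flavanone numbering (O1, C2, C3, C4, C4a, C5–C8, C8a; ring A = hexasubstituted benzene ring, ring B = 4-hydroxyphenyl ring, ring C = pyranone ring). The stereocentre of the target SMILES is read as 2S.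

Step 1
Reactants: 1 2,4,6-trihydroxybenzaldehyde
Product: 2 2-hydroxy-4,6-bis(methoxymethoxy)benzaldehyde
Conditions: MOMCl (2.1 equiv), i-Pr2NEt, CH2Cl2, 0 °C to rt
Reagents that add atoms: chloromethyl methyl ether (MOMCl), COCCl
Why: Williamson-type O-alkylation that should stop at the bis-ether, because the last ortho hydroxyl (future C8a–OH) is locked in a hydrogen bond to the formyl oxygen and is far less nucleophilic.

Step 2
Reactants: 2 2-hydroxy-4,6-bis(methoxymethoxy)benzaldehyde
Product: 4 3,5-bis(methoxymethoxy)-2-methylphenol, via aryl ethyl carbonate 3 (not isolated)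
Conditions: ClCO2Et, Et3N, THF, 0 °C; then NaBH4, THF–H2O, 0 °C to rt
Reagents that add atoms: ethyl chloroformate, CCOC(=O)Cl (its atoms are carried only by 3 and leave again)
Why: Reductive deoxygenation of a salicylaldehyde through an o-quinone methide, in which NaBH4 reduces the formyl group of 3, the ethoxycarbonyl group migrates to the benzylic oxygen and is expelled, and a second hydride adds to the quinone methide, conditions to which MOM acetals are inert.

Step 3
Reactants: 4 3,5-bis(methoxymethoxy)-2-methylphenol; 5 prenyl bromide (1-bromo-3-methylbut-2-ene)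
Product: 7 3,5-bis(methoxymethoxy)-2-methyl-4-(3-methylbut-2-en-1-yl)phenol, via dilithio species 6 (not isolated)
Conditions: n-BuLi (2.2 equiv), THF, 0 °C to rt; then 5, −78 °C to 0 °C; H2O
Reagents that add atoms: n-butyllithium, [Li]CCCC (lithium only in 6)
Why: Directed ortho metalation, in which the second equivalent of base is held by both OMOM groups and removes the proton between them (future C6) rather than the one beside the deactivating phenoxide, and the aryllithium then displaces bromide at the primary carbon of 5.

Step 4
Reactants: 7 3,5-bis(methoxymethoxy)-2-methyl-4-(3-methylbut-2-en-1-yl)phenol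
Product: 8 2-iodo-3,5-bis(methoxymethoxy)-6-methyl-4-(3-methylbut-2-en-1-yl)phenol
Conditions: I2 (1.0 equiv), NaHCO3, THF–H2O, 0 °C
Reagents that add atoms: iodine, II
Why: Electrophilic aromatic iodination at the only ring C–H left (future C4a), which is ortho to the free hydroxyl and ortho/para to the two OMOM groups and should take up iodine much faster than the trisubstituted alkene, which has no free neighbouring hydroxyl for iodoetherification.

Step 5
Reactants: 8 2-iodo-3,5-bis(methoxymethoxy)-6-methyl-4-(3-methylbut-2-en-1-yl)phenol
Product: 11 3,5-bis(methoxymethoxy)-2-methyl-4-(3-methylbut-2-en-1-yl)-6-(trimethylsilyl)phenyl trifluoromethanesulfonate, via O-silyl ether 9 (not isolated), via lithium phenoxide 10 (not isolated)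
Conditions: (Me3Si)2NH, THF, 65 °C, evaporate; n-BuLi, THF, −78 °C; Tf2O, −78 °C to 0 °C
Reagents that add atoms: hexamethyldisilazane, C[Si](C)(C)N[Si](C)(C)C; n-butyllithium, [Li]CCCC (lithium only in 10); trifluoromethanesulfonic anhydride, O=S(=O)(OS(=O)(=O)C(F)(F)F)C(F)(F)F
Why: Standard sequence to o-silylaryl triflates, namely O-silylation, iodine–lithium exchange (faster at −78 °C than any allylic or benzylic deprotonation), retro-Brook 1,3-shift of silicon from oxygen to C4a and triflation of the released C8a phenoxide.

Step 6
Reactants: 12 4'-hydroxyacetophenone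
Product: 13 4'-(methoxymethoxy)acetophenone
Conditions: MOMCl, i-Pr2NEt, CH2Cl2, 0 °C to rt
Reagents that add atoms: chloromethyl methyl ether (MOMCl), COCCl
Why: Williamson-type O-alkylation of the only hydroxyl group, giving the same acetal protecting group as on ring A so that one final operation frees all phenols.

Step 7
Reactants: 13 4'-(methoxymethoxy)acetophenone
Product: 14 methyl 3-[4-(methoxymethoxy)phenyl]-3-oxopropanoate
Conditions: NaH (2.2 equiv), (MeO)2CO, THF, 65 °C; AcOH quench
Reagents that add atoms: dimethyl carbonate, COC(=O)OC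
Why: Crossed Claisen condensation of the methyl ketone enolate with non-enolisable dimethyl carbonate, driven to completion by deprotonation of the β-keto ester formed.

Step 8
Reactants: 14 methyl 3-[4-(methoxymethoxy)phenyl]-3-oxopropanoate
Product: 15 methyl (S)-3-hydroxy-3-[4-(methoxymethoxy)phenyl]propanoate
Conditions: RuCl(p-cymene)[(S,S)-TsDPEN] (0.5 mol %), HCO2H–Et3N (5:2), EtOAc, 30 °C
Reagents that add atoms: none
Why: Noyori asymmetric transfer hydrogenation, in which the (S,S)-catalyst recognises the aryl group of aryl ketones through a CH–π contact with its arene ligand and delivers hydride to the face that gives the S carbinol, which becomes C2 of the target.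

Step 9
Reactants: 15 methyl (S)-3-hydroxy-3-[4-(methoxymethoxy)phenyl]propanoate
Product: 16 methyl (S)-3-[4-(methoxymethoxy)phenyl]-3-(trimethylsilyloxy)propanoate
Conditions: Me3SiCl, imidazole, CH2Cl2, 0 °C
Reagents that add atoms: chlorotrimethylsilane, C[Si](C)(C)Cl
Why: Routine O-silylation that touches no bond at the stereocentre and turns the alcohol into a proton-free, fluoride-releasable alkoxide source.

Step 10
Reactants: 11 3,5-bis(methoxymethoxy)-2-methyl-4-(3-methylbut-2-en-1-yl)-6-(trimethylsilyl)phenyl trifluoromethanesulfonate; 16 methyl (S)-3-[4-(methoxymethoxy)phenyl]-3-(trimethylsilyloxy)propanoate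
Product: 19 (S)-5,7-bis(methoxymethoxy)-2-[4-(methoxymethoxy)phenyl]-8-methyl-6-(3-methylbut-2-en-1-yl)chroman-4-one, via aryne 17 (not isolated), via aryl anion 18 (not isolated)
Conditions: 16 (1.0 equiv), CsF, 18-crown-6, THF, 0 °C to rt, 11 (1.2 equiv) added slowly; pH 7 buffer quench
Reagents that add atoms: cesium fluoride, [Cs+].[F-] (cesium only in 18)
Why: Proposed new method: fluoride removes the silyl group at C4a of 11 and triflate leaves from C8a to give aryne 17, while fluoride (and then the methoxide set free in every turnover) unmasks the alkoxide of 16 in a medium without O–H protons; the alkoxide oxygen adds to C8a (bond O1–C8a) and the resulting C4a aryl anion 18 attacks the methyl ester carbon (bond C4–C4a) and expels methoxide. The closest known reaction type is the tandem addition/acyl substitution of arynes with methyl salicylates (to xanthones) and with α-amino esters (to indolin-3-ones), and the new element is an aliphatic β-oxido ester as the four-atom partner. Ring C closes by 6-exo-trig attack of the in-plane aryl anion on the ester carbonyl, so that overall O1–C2–C3–C4 is annulated onto C8a–C4a in a formal [4+2] sense. No stereocentre is created: C2 arrives as S from 16 and none of its four bonds is touched, so its configuration should be carried over unchanged. The step needs regioselective addition, which the C5 OMOM group secures because its inductive pull distorts the aryne so that nucleophiles enter at the remote carbon C8a and charge builds up at C4a between two oxygen-bearing carbons, an electronic bias expected to outweigh the small steric cost of the C8 methyl group. It also needs acyl capture to outrun protonation and the ene reaction of the prenyl group, which the proton-free release of the alkoxide, the short distance to the ester and the slow addition of 11 should provide, while methoxide is scavenged as MeOSiMe3 so that ring C is not reopened by base.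

Step 11
Reactants: 19 (S)-5,7-bis(methoxymethoxy)-2-[4-(methoxymethoxy)phenyl]-8-methyl-6-(3-methylbut-2-en-1-yl)chroman-4-one
Product: 20 (S)-5,7-dihydroxy-2-(4-hydroxyphenyl)-8-methyl-6-(3-methylbut-2-en-1-yl)chroman-4-one (5,7,4'-trihydroxy-8-methyl-6-prenylflavanone)
Conditions: HCl (cat.), MeOH, 40 °C
Reagents that add atoms: none
Why: Acid-catalysed acetal exchange with methanol removes all three MOM groups under mild conditions of the kind used for prenylated flavanones, avoiding the basic media in which C2 would be scrambled through the chalcone.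

**Compound list**
1 | 2,4,6-trihydroxybenzaldehyde | O=Cc1c(O)cc(O)cc1O | starting material
2 | 2-hydroxy-4,6-bis(methoxymethoxy)benzaldehyde | O=Cc1c(O)cc(OCOC)cc1OCOC | intermediate
3 | ethyl 2-formyl-3,5-bis(methoxymethoxy)phenyl carbonate (not isolated) | CCOC(=O)Oc1cc(OCOC)cc(OCOC)c1C=O | intermediate
4 | 3,5-bis(methoxymethoxy)-2-methylphenol | Cc1c(O)cc(OCOC)cc1OCOC | intermediate
5 | prenyl bromide (1-bromo-3-methylbut-2-ene) | CC(C)=CCBr | starting material
6 | lithium 4-lithio-3,5-bis(methoxymethoxy)-2-methylphenoxide (not isolated) | [Li]Oc1cc(OCOC)c([Li])c(OCOC)c1C | intermediate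
7 | 3,5-bis(methoxymethoxy)-2-methyl-4-(3-methylbut-2-en-1-yl)phenol | CC(C)=CCc1c(OCOC)cc(O)c(C)c1OCOC | intermediate
8 | 2-iodo-3,5-bis(methoxymethoxy)-6-methyl-4-(3-methylbut-2-en-1-yl)phenol | CC(C)=CCc1c(OCOC)c(I)c(O)c(C)c1OCOC | intermediate
9 | [2-iodo-3,5-bis(methoxymethoxy)-6-methyl-4-(3-methylbut-2-en-1-yl)phenoxy]trimethylsilane (not isolated) | CC(C)=CCc1c(OCOC)c(I)c(O[Si](C)(C)C)c(C)c1OCOC | intermediate
10 | lithium 3,5-bis(methoxymethoxy)-2-methyl-4-(3-methylbut-2-en-1-yl)-6-(trimethylsilyl)phenoxide (not isolated) | CC(C)=CCc1c(OCOC)c([Si](C)(C)C)c(O[Li])c(C)c1OCOC | intermediate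
11 | 3,5-bis(methoxymethoxy)-2-methyl-4-(3-methylbut-2-en-1-yl)-6-(trimethylsilyl)phenyl trifluoromethanesulfonate | CC(C)=CCc1c(OCOC)c([Si](C)(C)C)c(OS(=O)(=O)C(F)(F)F)c(C)c1OCOC | intermediate
12 | 4'-hydroxyacetophenone | CC(=O)c1ccc(O)cc1 | starting material
13 | 4'-(methoxymethoxy)acetophenone | CC(=O)c1ccc(OCOC)cc1 | intermediate
14 | methyl 3-[4-(methoxymethoxy)phenyl]-3-oxopropanoate | COC(=O)CC(=O)c1ccc(OCOC)cc1 | intermediate
15 | methyl (S)-3-hydroxy-3-[4-(methoxymethoxy)phenyl]propanoate | COC(=O)C[C@@H](c1ccc(OCOC)cc1)O | intermediate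
16 | methyl (S)-3-[4-(methoxymethoxy)phenyl]-3-(trimethylsilyloxy)propanoate | COC(=O)C[C@@H](c1ccc(OCOC)cc1)O[Si](C)(C)C | intermediate
17 | 3,5-bis(methoxymethoxy)-6-methyl-4-(3-methylbut-2-en-1-yl)-1,2-didehydrobenzene, the C4a≡C8a aryne (not isolated) | CC(C)=CCC1=C(OCOC)C#CC(C)=C1OCOC | intermediate
18 | cesium salt of the C4a aryl anion of methyl (S)-3-[3,5-bis(methoxymethoxy)-2-methyl-4-(3-methylbut-2-en-1-yl)phenoxy]-3-[4-(methoxymethoxy)phenyl]propanoate (not isolated) | COC(=O)C[C@@H](c1ccc(OCOC)cc1)Oc1c(C)c(OCOC)c(CC=C(C)C)c(OCOC)[c-]1.[Cs+] | intermediate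
19 | (S)-5,7-bis(methoxymethoxy)-2-[4-(methoxymethoxy)phenyl]-8-methyl-6-(3-methylbut-2-en-1-yl)chroman-4-one | CC(C)=CCc1c(OCOC)c(C)c2c(c1OCOC)C(=O)C[C@@H](c1ccc(OCOC)cc1)O2 | intermediate
20 | (S)-5,7-dihydroxy-2-(4-hydroxyphenyl)-8-methyl-6-(3-methylbut-2-en-1-yl)chroman-4-one | CC(C)=CCc1c(O)c(C)c2c(c1O)C(=O)C[C@@H](c1ccc(O)cc1)O2 | target

**Step count**
- Total step count: 11.
- Longest linear sequence: 7 steps (steps 1, 2, 3, 4, 5, 10, 11). Steps 6–9 form the second branch.

**Steps most likely to fail**

1. Step 10.
- What may go wrong: the acidic C3 protons may quench the C4a aryl anion, after which the aryloxide is lost by β-elimination. The alkoxide may add at C4a instead of C8a. The free alkoxide may undergo retro-aldol cleavage or oligomerisation. Base may open and reclose ring C and so erode C2.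
- Fallback (known chemistry): the ether bond is made at C2 instead of C8a, and the aryl anion comes from halogen–metal exchange. It sets out from 8 and 14 and comes back at 19. Keto ester 14 is reduced as in step 8, but with RuCl(p-cymene)[(R,R)-TsDPEN], to methyl (R)-3-hydroxy-3-[4-(methoxymethoxy)phenyl]propanoate F1. A Mitsunobu reaction of iodophenol 8 with this alcohol (PPh3, DIAD, toluene, 0 °C) should give, with inversion at the carbinol carbon, methyl (S)-3-[2-iodo-3,5-bis(methoxymethoxy)-6-methyl-4-(3-methylbut-2-en-1-yl)phenoxy]-3-[4-(methoxymethoxy)phenyl]propanoate F2. Iodine–magnesium exchange (i-PrMgCl·LiCl, THF, −40 °C to 0 °C) then triggers a Parham-type cyclisation onto the methyl ester and delivers 19.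

2. Step 3.
- What may go wrong: the second deprotonation may stall on the electron-rich phenoxide, or occur beside the phenoxide oxygen (future C4a). The phenoxide may also be O-alkylated.
- Fallback: a mono-anion of a fully capped arene replaces the dianion, with a bulky non-directing silyl ether shielding C4a. It sets out from 4 and comes back at 7. Phenol 4 is silylated (TBSCl, imidazole, DMF, rt) to tert-butyl[3,5-bis(methoxymethoxy)-2-methylphenoxy]dimethylsilane F3. Lithiation between the two OMOM groups (n-BuLi, THF, 0 °C) and alkylation with 5 should give tert-butyl[3,5-bis(methoxymethoxy)-2-methyl-4-(3-methylbut-2-en-1-yl)phenoxy]dimethylsilane F4. Treatment with Bu4NF (THF, 0 °C) returns 7.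

3. Step 11.
- What may go wrong: acid may cyclise the prenyl group onto the freed C5 or C7 hydroxyl, or add methanol to the alkene. Acid may also ionise the C2–O1 bond next to the electron-rich ring B, with loss of configuration.
- Fallback: the acetals are exchanged for silyl ethers without Brønsted acid and then hydrolysed at neutral pH. It sets out from 19 and comes back at 20. Me3SiOTf and 2,2'-bipyridyl (MeCN, 0 °C) should convert the three aryl MOM ethers into (S)-8-methyl-6-(3-methylbut-2-en-1-yl)-5,7-bis(trimethylsilyloxy)-2-[4-(trimethylsilyloxy)phenyl]chroman-4-one F5. Addition of water at rt cleaves F5 to 20.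

**Further compounds**
F1 | step 10 | methyl (R)-3-hydroxy-3-[4-(methoxymethoxy)phenyl]propanoate | COC(=O)C[C@H](c1ccc(OCOC)cc1)O
F2 | step 10 | methyl (S)-3-[2-iodo-3,5-bis(methoxymethoxy)-6-methyl-4-(3-methylbut-2-en-1-yl)phenoxy]-3-[4-(methoxymethoxy)phenyl]propanoate | COC(=O)C[C@@H](c1ccc(OCOC)cc1)Oc1c(C)c(OCOC)c(CC=C(C)C)c(OCOC)c1I
F3 | step 3 | tert-butyl[3,5-bis(methoxymethoxy)-2-methylphenoxy]dimethylsilane | Cc1c(O[Si](C)(C)C(C)(C)C)cc(OCOC)cc1OCOC
F4 | step 3 | tert-butyl[3,5-bis(methoxymethoxy)-2-methyl-4-(3-methylbut-2-en-1-yl)phenoxy]dimethylsilane | CC(C)=CCc1c(OCOC)cc(O[Si](C)(C)C(C)(C)C)c(C)c1OCOC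
F5 | step 11 | (S)-8-methyl-6-(3-methylbut-2-en-1-yl)-5,7-bis(trimethylsilyloxy)-2-[4-(trimethylsilyloxy)phenyl]chroman-4-one | CC(C)=CCc1c(O[Si](C)(C)C)c(C)c2c(c1O[Si](C)(C)C)C(=O)C[C@@H](c1ccc(O[Si](C)(C)C)cc1)O2
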